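**Strategy.** The synthesis rests on disconnecting the butenolide at its ring O–C15H2 bond (labdane numbering; lactone ring O–C15–C14=C13–C16). The allylic C15–O/C13=C14 unit of that ring is the isomer of a terminal allene, so the last ring is closed by an AuCl3-catalysed 5-endo cyclisation of a tert-butyl 2-alkylbuta-2,3-dienoate. In one operation the ester carbonyl oxygen bonds to C15, the C13=C14 alkene is placed and the tert-butyl group leaves. The precursor is an open-chain allenoate on an acetal-protected ent-labdane decalin, made by an enantioselective polyene bicyclisation with [Ir(cod)Cl]2 and a chiral phosphoramidite, aldol–Cannizzaro bis-hydroxymethylation at C4 and epoxide-to-aldehyde rearrangement at C8.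

Key step: step 16

**Remarks and assumptions**
- Decalins are described with labdane locants: C1–C10 ring carbons, angular methyl on C10, C17 on C8, C11–C12 on C9, C18/C19 on C4, butenolide C13–C16. α/β refer to the usual steroid-type drawing. All decalins are trans-fused with 5β-H and 10α-methyl.
- Assumption: the (S)-configured ligand in step 8 is taken as the enantiomer that gives the 5β-H/10α-methyl series. If the sense of induction is the opposite, the (R)-ligand is used without other change.
- The C4 configuration of 14–19 has no consequence, because C4 carries two identical CH2OH groups from 20 onward.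

**Route**

Step 1
Reactants: 1 5-chloropent-1-yne
Product: 4 (E)-7-chloro-4-methylhept-3-en-1-ol, via (E)-alkenyldimethylalane 2 (not isolated), via lithium alkenylalanate 3 (not isolated)
Conditions: Me3Al (2 equiv), Cp2ZrCl2 (20 mol %), CH2Cl2, 0 °C to rt; volatiles removed; n-BuLi, hexane–THF, −78 °C; ethylene oxide, −78 to 0 °C; aq. NH4Cl
Reagents that add atoms: trimethylaluminium, C[Al](C)C; ethylene oxide, C1CO1
Why: Cp2ZrCl2-catalysed Negishi carboalumination adds methyl and aluminium syn across the terminal alkyne with aluminium on the terminal carbon, and the derived alanate opens ethylene oxide with retention of alkene geometry, which sets the E trisubstituted alkene (methyl cis to the hydroxyethyl arm) while the remote primary chloride is not attacked at low temperature.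

Step 2
Reactants: 4 (E)-7-chloro-4-methylhept-3-en-1-ol
Product: 5 (E)-7-chloro-1-iodo-4-methylhept-3-ene
Conditions: I2, PPh3, imidazole, CH2Cl2, 0 °C
Reagents that add atoms: iodine, II
Why: Appel-type iodination (alkoxyphosphonium, then SN2 by iodide) converts the primary alcohol without touching the alkene or the chloride.

Step 3
Reactants: 6 2,3-dihydrofuran; 5 (E)-7-chloro-1-iodo-4-methylhept-3-ene
Product: 8 5-[(E)-7-chloro-4-methylhept-3-en-1-yl]-2,3-dihydrofuran, via 5-lithio-2,3-dihydrofuran 7 (not isolated)
Conditions: t-BuLi, THF, −78 to 0 °C; then 5, −78 °C to rt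
Reagents that add atoms: none
Why: Deprotonation of the enol-ether α-vinyl C–H and SN2 alkylation of the vinyllithium by the homoallylic iodide is a standard entry to 5-alkyl-2,3-dihydrofurans; the remote chloride, a far poorer leaving group, is untouched.

Step 4
Reactants: 8 5-[(E)-7-chloro-4-methylhept-3-en-1-yl]-2,3-dihydrofuran
Product: 9 (3Z,7E)-11-chloro-8-methyl-4-[(trimethylsilyl)methyl]undeca-3,7-dien-1-ol
Conditions: Me3SiCH2MgCl, NiCl2(PPh3)2 (5 mol %), benzene, reflux; aq. NH4Cl
Reagents that add atoms: (trimethylsilyl)methylmagnesium chloride, C[Si](C)(C)C[Mg]Cl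
Why: NiCl2(PPh3)2-catalysed Kumada-type coupling with cleavage of the vinylic C–O bond opens the dihydrofuran with retention at the alkene, so CH2SiMe3 takes the place of oxygen cis to the hydroxyethyl arm (3Z), the geometry that later places the C9 side chain equatorial; the alkyl chloride is inert to this catalyst.

Step 5
Reactants: 9 (3Z,7E)-11-chloro-8-methyl-4-[(trimethylsilyl)methyl]undeca-3,7-dien-1-ol
Product: 10 (3Z,7E)-11-iodo-8-methyl-4-[(trimethylsilyl)methyl]undeca-3,7-dien-1-ol
Conditions: NaI, acetone, reflux
Reagents that add atoms: sodium iodide, [Na+].[I-]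
Why: Finkelstein exchange (SN2) of the primary chloride, driven by precipitation of NaCl, prepares the head group for lithium–iodine exchange.

Step 6
Reactants: 10 (3Z,7E)-11-iodo-8-methyl-4-[(trimethylsilyl)methyl]undeca-3,7-dien-1-ol
Product: 11 (3Z,7E)-1-chloro-11-iodo-8-methyl-4-[(trimethylsilyl)methyl]undeca-3,7-diene
Conditions: PPh3, CCl4, CH2Cl2, rt
Reagents that add atoms: carbon tetrachloride, ClC(Cl)(Cl)Cl
Why: Appel chlorination under neutral conditions turns the alcohol into a robust latent leaving group at C12 while allylsilane and iodide stay intact at room temperature.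

Step 7
Reactants: 11 (3Z,7E)-1-chloro-11-iodo-8-methyl-4-[(trimethylsilyl)methyl]undeca-3,7-diene
Product: 13 (7E,11Z)-14-chloro-7-methyl-11-[(trimethylsilyl)methyl]tetradeca-1,7,11-trien-3-ol (racemic), via primary alkyllithium 12 (not isolated)
Conditions: t-BuLi (2.1 equiv), Et2O–pentane, −78 °C; then CH2=CHCHO, −78 °C; aq. NH4Cl
Reagents that add atoms: acrolein, C=CC=O
Why: Lithium–iodine exchange is selective for the primary iodide over the primary chloride at −78 °C and the alkyllithium adds 1,2 to acrolein; the carbinol centre is racemic by design because it is erased on ionisation in step 8.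

Step 8
Reactants: 13 (7E,11Z)-14-chloro-7-methyl-11-[(trimethylsilyl)methyl]tetradeca-1,7,11-trien-3-ol
Product: 14 9α-(2-chloroethyl)-10α-methyl-8-methylidene-4β-vinyl-trans-decalin (5β-H; 9β-H)
Conditions: [Ir(cod)Cl]2 (4 mol %), (S)-BINOL phosphoramidite of 5H-dibenz[b,f]azepine (P,olefin ligand, 16 mol %), Zn(OTf)2 (20 mol %), ClCH2CH2Cl, rt
Reagents that add atoms: none
Why: Enantioselective allylic-alcohol-initiated cation–olefin polycyclisation with [Ir(cod)Cl]2 and the phosphoramidite: Zn(OTf)2-assisted ionisation gives an iridium-bound allyl cation whose face is fixed by the chiral ligand, the E alkene and the allylsilane add through a chair–chair array (trans fusion at C5/C10, equatorial vinyl at C4, equatorial C9 chain cis to the angular methyl), and loss of the silyl group places the alkene regiospecifically at C8=C17.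

Step 9
Reactants: 14 9α-(2-chloroethyl)-10α-methyl-8-methylidene-4β-vinyl-trans-decalin
Product: 15 8β,17-epoxide of 14 (spiro-oxirane at C8; oxygen on the β face)
Conditions: m-CPBA (1.05 equiv), NaHCO3, CH2Cl2, 0 °C
Reagents that add atoms: 3-chloroperoxybenzoic acid, OOC(=O)c1cccc(Cl)c1
Why: Prilezhaev epoxidation should be chemoselective for the more electron-rich 1,1-disubstituted exocyclic alkene over the monosubstituted vinyl group, the peracid approaching from the β face opposite the axial angular methyl (the C8 configuration is in any case reset in step 10).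

Step 10
Reactants: 15 8β,17-epoxide
Product: 17 9α-(2-chloroethyl)-8β-(dimethoxymethyl)-10α-methyl-4β-vinyl-trans-decalin, via 8β-formyl aldehyde 16 (not isolated)
Conditions: BF3·OEt2 (0.2 equiv), CH2Cl2, −78 °C; then HC(OMe)3, MeOH, −78 °C to rt
Reagents that add atoms: trimethyl orthoformate, COC(OC)OC; methanol, CO
Why: Meinwald rearrangement: BF3 opens the epoxide at tertiary C8 and hydride migrates from C17 anti to the departing oxygen, giving the 8β (equatorial) aldehyde, which is also the thermodynamically favoured epimer, and acid-catalysed acetalisation in the same flask masks it.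

Step 11
Reactants: 17 8β-(dimethoxymethyl)-4β-vinyl decalin
Product: 18 9α-(2-chloroethyl)-8β-(dimethoxymethyl)-4β-formyl-10α-methyl-trans-decalin
Conditions: O3, pyridine (cat.), CH2Cl2, −78 °C; then Me2S
Reagents that add atoms: ozone, [O-][O+]=O
Why: Ozonolysis with reductive work-up cleaves the only remaining alkene to the C4 aldehyde; acetal and alkyl chloride are inert.

Step 12
Reactants: 18 4β-formyl decalin
Product: 20 9α-(2-chloroethyl)-8β-(dimethoxymethyl)-4,4-bis(hydroxymethyl)-10α-methyl-trans-decalin, via aldol adduct 19 (not isolated)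
Conditions: aq. HCHO (37 %), KOH, MeOH–THF–H2O, 0 to 40 °C
Reagents that add atoms: formaldehyde, C=O
Why: Tollens reaction: aldol addition of the C4 enolate to formaldehyde makes C4 quaternary and the now non-enolisable aldehyde is reduced by crossed Cannizzaro hydride transfer from formaldehyde, which leaves two identical CH2OH groups on C4; the unactivated primary chloride should survive at this temperature.

Step 13
Reactants: 20 4,4-bis(hydroxymethyl) decalin
Product: 21 isopropylidene acetal of 20 (spiro-1,3-dioxane at C4)
Conditions: Me2C(OMe)2, PPTS (cat.), CH2Cl2, rt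
Reagents that add atoms: 2,2-dimethoxypropane, COC(C)(C)OC
Why: Acid-catalysed transacetalisation gives the six-membered acetonide of the 1,3-diol, which shields both hydroxyls from acetyl chloride in step 15.

Step 14
Reactants: 21 acetonide chloride; 22 tert-butyl (triphenylphosphoranylidene)acetate
Product: 24 [1-(tert-butoxycarbonyl)-3-(decalin-9α-yl)propyl]triphenylphosphonium iodide, via primary iodide 23 (not isolated)
Conditions: NaI, MeCN, reflux
Reagents that add atoms: sodium iodide, [Na+].[I-]
Why: In situ Finkelstein exchange gives the primary iodide, which C-alkylates the stabilised phosphorus ylide (SN2) to the phosphonium salt; the new α-centre forms as a mixture and is erased in step 15.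

Step 15
Reactants: 24 phosphonium iodide
Product: 26 tert-butyl 2-[2-(protected decalin-9α-yl)ethyl]buta-2,3-dienoate, via α-alkylated ylide 25 (not isolated)
Conditions: Et3N (2.2 equiv), AcCl (1.1 equiv), CH2Cl2, 0 °C to rt
Reagents that add atoms: acetyl chloride, CC(Cl)=O
Why: Et3N regenerates the α-substituted ylide and converts acetyl chloride into ketene, and the Wittig reaction of the two gives the terminal allene, a standard synthesis of 2-substituted buta-2,3-dienoates.

Step 16
Reactants: 26 tert-butyl allenoate
Product: 27 protected butenolide: 3-[2-(decalin-9α-yl)ethyl]furan-2(5H)-one with acetonide at C4 and dimethyl acetal at C8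
Conditions: AuCl3 (5 mol %), CH2Cl2, rt
Reagents that add atoms: none
Why: AuCl3 coordinates the terminal C14=C15 bond of the allene and the ester carbonyl oxygen attacks C15, forming the O–C15 bond and a vinylgold oxocarbenium ion; loss of the tert-butyl cation as isobutene unveils the lactone carbonyl and the proton set free cleaves the C14–Au bond. The closest known reaction type is the AuCl3-catalysed cyclisation of tert-butyl allenoates to butenolides, related to the AgNO3-catalysed cycloisomerisation of allenoic acids. The five-membered ring (O, C15, C14, C13, C16) closes in the 5-endo-trig mode at the unsubstituted allene terminus. No stereocentre is created. The step needs regioselectivity for C15 over the central C14 and for the carbonyl oxygen over the acetal oxygens: only attack at C15 gives an unstrained ring with C13=C14 conjugated to the carbonyl, and only the carbonyl oxygen is held within reach of C15. Any partial loss of the acetals under the Lewis acid is harmless because both are removed in step 17.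

Step 17
Reactants: 27 protected butenolide
Product: 28 target: 8β-formyl-4,4-bis(hydroxymethyl)-10α-methyl-9α-[2-(2-oxo-2,5-dihydrofuran-3-yl)ethyl]-trans-decalin (5β-H; 8α-H; 9β-H)
Conditions: 1 M HCl, THF, rt
Reagents that add atoms: water, O
Why: Acid-catalysed hydrolysis of the dimethyl acetal and the acetonide liberates the aldehyde and the diol; the butenolide is stable to acid and the equatorial C8 aldehyde, trans to the C9 chain, is the thermodynamic epimer and so should not be scrambled.

**Compound list**

1 | 5-chloropent-1-yne | C#CCCCCl | starting material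
2 | (E)-(5-chloro-2-methylpent-1-en-1-yl)dimethylalane | ClCCC/C(C)=C/[Al](C)C | intermediate
3 | lithium butyl[(E)-5-chloro-2-methylpent-1-en-1-yl]dimethylalanate | [Li+].CCCC[Al-](C)(C)/C=C(\C)CCCCl | intermediate
4 | (E)-7-chloro-4-methylhept-3-en-1-ol | ClCCC/C(C)=C/CCO | intermediate
5 | (E)-7-chloro-1-iodo-4-methylhept-3-ene | ClCCC/C(C)=C/CCI | intermediate
6 | 2,3-dihydrofuran | C1=COCC1 | starting material
7 | 5-lithio-2,3-dihydrofuran | [Li]C1=CCCO1 | intermediate
8 | 5-[(E)-7-chloro-4-methylhept-3-en-1-yl]-2,3-dihydrofuran | ClCCC/C(C)=C/CCC1=CCCO1 | intermediate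
9 | (3Z,7E)-11-chloro-8-methyl-4-[(trimethylsilyl)methyl]undeca-3,7-dien-1-ol | ClCCC/C(C)=C/CC/C(C[Si](C)(C)C)=C/CCO | intermediate
10 | (3Z,7E)-11-iodo-8-methyl-4-[(trimethylsilyl)methyl]undeca-3,7-dien-1-ol | ICCC/C(C)=C/CC/C(C[Si](C)(C)C)=C/CCO | intermediate
11 | (3Z,7E)-1-chloro-11-iodo-8-methyl-4-[(trimethylsilyl)methyl]undeca-3,7-diene | ICCC/C(C)=C/CC/C(C[Si](C)(C)C)=C/CCCl | intermediate
12 | primary alkyllithium from 11 (lithium in place of iodine) | [Li]CCC/C(C)=C/CC/C(C[Si](C)(C)C)=C/CCCl | intermediate
13 | (7E,11Z)-14-chloro-7-methyl-11-[(trimethylsilyl)methyl]tetradeca-1,7,11-trien-3-ol (racemic carbinol) | C=CC(O)CCC/C(C)=C/CC/C(C[Si](C)(C)C)=C/CCCl | intermediate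
14 | 9α-(2-chloroethyl)-10α-methyl-8-methylidene-4β-vinyl-trans-decalin (5β-H; 9β-H) | C[C@@]12CCC[C@H](C=C)[C@H]1CCC(=C)[C@H]2CCCl | intermediate
15 | 8β,17-epoxide of 14 | C[C@@]12CCC[C@H](C=C)[C@H]1CC[C@@]3(CO3)[C@H]2CCCl | intermediate
16 | 9α-(2-chloroethyl)-8β-formyl-10α-methyl-4β-vinyl-trans-decalin | C[C@@]12CCC[C@H](C=C)[C@H]1CC[C@H](C=O)[C@H]2CCCl | intermediate
17 | 9α-(2-chloroethyl)-8β-(dimethoxymethyl)-10α-methyl-4β-vinyl-trans-decalin | C[C@@]12CCC[C@H](C=C)[C@H]1CC[C@H](C(OC)OC)[C@H]2CCCl | intermediate
18 | 9α-(2-chloroethyl)-8β-(dimethoxymethyl)-4β-formyl-10α-methyl-trans-decalin | C[C@@]12CCC[C@H](C=O)[C@H]1CC[C@H](C(OC)OC)[C@H]2CCCl | intermediate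
19 | 4α-formyl-4β-(hydroxymethyl) aldol adduct of 18 (expected major C4 epimer) | C[C@@]12CCC[C@@](CO)(C=O)[C@H]1CC[C@H](C(OC)OC)[C@H]2CCCl | intermediate
20 | 9α-(2-chloroethyl)-8β-(dimethoxymethyl)-4,4-bis(hydroxymethyl)-10α-methyl-trans-decalin | C[C@@]12CCCC(CO)(CO)[C@H]1CC[C@H](C(OC)OC)[C@H]2CCCl | intermediate
21 | acetonide of 20 (spiro-2,2-dimethyl-1,3-dioxane at C4) | C[C@@]12CCCC3(COC(C)(C)OC3)[C@H]1CC[C@H](C(OC)OC)[C@H]2CCCl | intermediate
22 | tert-butyl (triphenylphosphoranylidene)acetate | CC(C)(C)OC(=O)C=P(c1ccccc1)(c1ccccc1)c1ccccc1 | starting material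
23 | primary iodide corresponding to 21 (9α-(2-iodoethyl)) | C[C@@]12CCCC3(COC(C)(C)OC3)[C@H]1CC[C@H](C(OC)OC)[C@H]2CCI | intermediate
24 | phosphonium iodide: Ph3P+ on the ester α-carbon (C13), mixture at C13 | C[C@@]12CCCC3(COC(C)(C)OC3)[C@H]1CC[C@H](C(OC)OC)[C@H]2CCC(C(=O)OC(C)(C)C)[P+](c1ccccc1)(c1ccccc1)c1ccccc1.[I-] | intermediate
25 | α-alkylated ylide from 24 | C[C@@]12CCCC3(COC(C)(C)OC3)[C@H]1CC[C@H](C(OC)OC)[C@H]2CCC(C(=O)OC(C)(C)C)=P(c1ccccc1)(c1ccccc1)c1ccccc1 | intermediate
26 | tert-butyl 2-substituted buta-2,3-dienoate (C13=C14=C15 allene, C16 ester) | C[C@@]12CCCC3(COC(C)(C)OC3)[C@H]1CC[C@H](C(OC)OC)[C@H]2CCC(=C=C)C(=O)OC(C)(C)C | intermediate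
27 | protected butenolide (acetonide at C4, dimethyl acetal at C8) | C[C@@]12CCCC3(COC(C)(C)OC3)[C@H]1CC[C@H](C(OC)OC)[C@H]2CCC1=CCOC1=O | intermediate
28 | 8β-formyl-4,4-bis(hydroxymethyl)-10α-methyl-9α-[2-(2-oxo-2,5-dihydrofuran-3-yl)ethyl]-trans-decalin | C[C@@]12CCCC(CO)(CO)[C@H]1CC[C@H](C=O)[C@H]2CCC1=CCOC1=O | target

**Step count and risk**

Total step count: 17. Longest linear sequence: 17 steps (1 to 28); 6 and 22 enter as purchased.

Steps most likely to fail:

1. Step 14. The C-alkylation of a stabilised ylide by an unactivated primary halide may be slow, so that prolonged heating leads to E2 elimination of the iodide or to decomposition of the ylide. The fallback sets out from 21 and comes back at 27. Finkelstein exchange (NaI, acetone) gives the iodide 23, here isolated. Alkylation of the dilithium salt of prop-2-yn-1-ol (LiC≡CCH2OLi, THF–DMPU) with 23 gives the 9α-(5-hydroxypent-3-yn-1-yl) alkynol F1. MsCl and Et3N give the propargylic mesylate F2. Hydroxycarbonylation with Pd(PPh3)4 (cat.), CO (1 atm), THF–H2O and 2,6-lutidine, by SN2′ displacement of the mesylate and CO insertion, gives the free 2-substituted buta-2,3-dienoic acid F3. AgNO3 (cat.) in acetone cycloisomerises F3 to 27, making the same O–C15 bond.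

2. Step 10. The tertiary C8 cation may be diverted, by a 1,2-hydride shift from C9 followed by methyl migration from C10 or by proton loss to an allylic alcohol, before hydride arrives from C17. The fallback sets out from 15 and comes back at 16, using a radical instead of a cationic opening. Cp2TiCl (from Cp2TiCl2 and Zn) with 1,4-cyclohexadiene in THF opens the epoxide reductively in the anti-Markovnikov sense to the 8-(hydroxymethyl) alcohol F4. Dess–Martin oxidation gives aldehyde 16, which is equilibrated with DBU to the equatorial epimer if needed and then acetalised as in the second half of step 10.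

3. Step 16. Ring closure at the unsubstituted allene terminus may be slow, which would allow Lewis-acid ionisation of the acetals, oligomerisation of the allene or its isomerisation to a 1,3-diene. The fallback sets out from 26 and comes back at 27. Iodolactonisation (I2, NaHCO3, MeCN–H2O) closes the same O–C15 bond with loss of the tert-butyl group and gives the 4-iodobutenolide F5. Hydrodeiodination with Pd(OAc)2/PPh3 (cat.), HCO2H and Et3N in DMF gives 27.

Step 8 is ranked just below these because it applies an established catalyst system to its own substrate class, allylic alcohols with a 2-(silylmethyl)alkene terminator.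

**Further compounds**

F1 | step 14 | alkynol: 9α-(5-hydroxypent-3-yn-1-yl) decalin with acetonide and dimethyl acetal | C[C@@]12CCCC3(COC(C)(C)OC3)[C@H]1CC[C@H](C(OC)OC)[C@H]2CCC#CCO
F2 | step 14 | methanesulfonate of F1 | C[C@@]12CCCC3(COC(C)(C)OC3)[C@H]1CC[C@H](C(OC)OC)[C@H]2CCC#CCOS(C)(=O)=O
F3 | step 14 | 2-substituted buta-2,3-dienoic acid (free acid corresponding to 26) | C[C@@]12CCCC3(COC(C)(C)OC3)[C@H]1CC[C@H](C(OC)OC)[C@H]2CCC(=C=C)C(=O)O
F4 | step 10 | 9α-(2-chloroethyl)-8β-(hydroxymethyl)-10α-methyl-4β-vinyl-trans-decalin | C[C@@]12CCC[C@H](C=C)[C@H]1CC[C@H](CO)[C@H]2CCCl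
F5 | step 16 | 4-iodobutenolide (3-alkyl-4-iodofuran-2(5H)-one analogue of 27) | C[C@@]12CCCC3(COC(C)(C)OC3)[C@H]1CC[C@H](C(OC)OC)[C@H]2CCC1=C(I)COC1=O
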